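1. The constants come first, and I have to read them from the earlier runs.

| setting | oak | alder | elm | flask |
|---|---|---|---|---|
| left-handed substrate | 0.16 M | 0.16 M | 0.24 M | 0.16 M |
| right-handed substrate | 0.16 M | 0.16 M | 0.24 M | 0.16 M |
| reagent | 3 equiv | 3 equiv | 3 equiv | 3.00 equiv |
| catalyst | 6 mol% | 9.5 mol% | 4.3 mol% | 4.3 mol% |
| remark | run made earlier | run made earlier | run made earlier |  |

| run | time / h | left-handed product / % | left-handed substrate / % |
|---|---|---|---|
| oak | 3.00 | 0 | 49 |
| oak | 8.00 | 7 | 42 |
| oak | 15.0 | 14 | 38 |
| oak | 25.0 | 18 | 28 |
| alder | 3.00 | 4 | 45 |
| alder | 8.00 | 11 | 39 |
| alder | 15.0 | 16 | 33 |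
| alder | 25.0 | 27 | 23 |
| elm | 6.00 | 11 | 36 |
| elm | 12.0 | 18 | 33 |
| elm | 20.0 | 20 | 26 |
| elm | 25.0 | 29 | 22 |

(standard deviation of a reading: 2 percentage points)

- catalyst is single-handed; left-handed substrate and right-handed substrate are mirror images of each other, charged as a racemate, each of them at the stated concentration
- the numbers in the tables scatter by 2 percentage points (one standard deviation)

1. apparent order in reagent when 20% of the left-handed substrate and right-handed substrate together are converted (percent change of the rate of making left-handed product for one percent more reagent charged)
2. factor on the rate of making left-handed product when 20% of the left-handed substrate and right-handed substrate together are converted if catalyst is charged twice over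

2. Oak and alder share the flask's substrate and reagent charges. So I pool their losses of left-handed substrate at 25.0 h per unit of catalyst loading. For the flask this gives a first-order constant of 0.0151 h⁻¹. I treat it as pseudo-first-order, with the rate proportional to c(reagent)·c(catalyst)·c(left-handed substrate).

3. I carry the look time, 33.9 h: the time for left-handed substrate by itself to supply 20% conversion of both substrates.

4. Now the ladder. The look time comes first. The lifetime of left-handed substrate is longer, at 66.2 h. The lifetime of reagent is longer again, at 199 h. So at the look I expect the flask to hold 86.7% of its reagent.

5. Elm did not enter the constant, so it can test it. Scaling by c(reagent)·c(catalyst), elm's look time is 15.1 h, when left-handed substrate should stand at 30.0%. Elm reads 33% at 12.0 h and 26% at 20.0 h, which bracket that value.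

6. At a fixed conversion, the reagent used is a fixed amount. So one percent more charge raises c(reagent) by more than one percent, and I commit to an order of 1.15. The rate is linear in catalyst, so I commit to a factor of 2.

7. The forecast says 1.1 and 1.9, slightly below my numbers, and it warns that “The time courses look somewhat linear”.

8. The simulation gives an order of 1.3 and a factor of 2.23, from these equations:

    reagent + catalyst + left-handed substrate → catalyst + left-handed product (k = 0.0860 M⁻² min⁻¹)
    reagent + catalyst + right-handed substrate → catalyst + right-handed product (k = 0.0140 M⁻² min⁻¹)
    catalyst ⇌ dormant form (K = 0.480, k = 2.30 × 10⁻⁴ min⁻¹)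

9. The flask reaches the look at 30.1 h, sooner than my look time of 33.9 h, and there 76.6% of the catalyst is still catalyst. Right-handed substrate reacts too, but reagent goes into left-handed product faster than into right-handed product, by the selectivity factor of 6.1 at the start and by a factor of 4.4 at 30.0 h.

The data were generated by integration on assumed constants; scatter was added.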